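Rings are lettered A to H from the 3,5-dihydroxyphenoxy end. Everything rests on disconnecting the C5–O bonds of the pentaoxygenated rings B, D and F: each C5 hydroxyl, flanked by the C4 and C6 oxygens and para to the C2 ether oxygen leading to rings C, E and G, is traced back to a formyl carbon. One peracid treatment of the assembled octamer should convert all three C5 formyl groups into formates, making three aryl C–O bonds at once. The precursor is the heptadecamethyl octamer trialdehyde, whose formyl groups earlier activated each C2 fluoride for ether formation and kept rings B, D and F electron-poor.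

Key step: step 13

Remark: the target has no stereocentre, so no stereocontrol is needed; on rings B, D and F the text uses target locants (C1 oxygen toward ring A, C2 oxygen or fluorine toward ring H, C3 hydrogen, C4 and C6 methoxy, C5 formyl carbon or its oxygen replacement), while names of small compounds use their own numbering; the hydroquinone-type rings C and E are assumed to enter from commercial 4-hydroxy-3,5-dimethoxybenzaldehyde.

Step 1
Reactants: 1 4-fluoro-2,6-dimethoxybenzaldehyde
Product: 2 4-fluoro-3-iodo-2,6-dimethoxybenzaldehyde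
Conditions: NIS, TFA (cat.), MeCN, 0 °C to rt
Reagents that add atoms: N-iodosuccinimide, O=C1CCC(=O)N1I
Why: Electrophilic aromatic iodination should occur at one of the two equivalent free positions, each ortho and para to a methoxy group and meta to the formyl group, and the first iodine should slow a second substitution.

Step 2
Reactants: 2 4-fluoro-3-iodo-2,6-dimethoxybenzaldehyde
Product: 3 2-(4-fluoro-3-iodo-2,6-dimethoxyphenyl)-5,5-dimethyl-1,3-dioxane
Conditions: 2,2-dimethylpropane-1,3-diol, PPTS (cat.), toluene, reflux with azeotropic removal of water; Et3N quench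
Reagents that add atoms: 2,2-dimethylpropane-1,3-diol, OCC(C)(C)CO
Why: Acid-catalysed acetalisation should mask the formyl group as a base-stable 1,3-dioxane, which switches off its activation of the fluoride so that the copper couplings of steps 5 and 7 touch only the C–I bond.

Step 3
Reactants: 4 4-hydroxy-3,5-dimethoxybenzaldehyde
Product: 5 3,5-dimethoxy-4-(prop-2-en-1-yloxy)benzaldehyde
Conditions: allyl bromide, K2CO3, DMF, 50 °C
Reagents that add atoms: allyl bromide, C=CCBr
Why: Williamson O-alkylation of the acidic phenol with a reactive allylic halide is routine and installs a group that is stable to base and copper and is removable with palladium.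

Step 4
Reactants: 5 3,5-dimethoxy-4-(prop-2-en-1-yloxy)benzaldehyde
Product: 7 3,5-dimethoxy-4-(prop-2-en-1-yloxy)phenol, via aryl formate 6 (not isolated)
Conditions: 30% aq. H2O2, H2SO4 (cat.), MeOH, rt
Reagents that add atoms: hydrogen peroxide, OO
Why: Acid-catalysed Dakin-type oxidation, in which hydrogen peroxide adds to the formyl group and the para-alkoxyaryl group migrates to oxygen, should give the formate, which is methanolysed in the same pot, while the allyl ether is inert to hydrogen peroxide in the absence of a peracid.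

Step 5
Reactants: 3 2-(4-fluoro-3-iodo-2,6-dimethoxyphenyl)-5,5-dimethyl-1,3-dioxane; 7 3,5-dimethoxy-4-(prop-2-en-1-yloxy)phenol
Product: 8 2-{4-fluoro-2,6-dimethoxy-3-[3,5-dimethoxy-4-(prop-2-en-1-yloxy)phenoxy]phenyl}-5,5-dimethyl-1,3-dioxane
Conditions: CuI (cat.), N,N-dimethylglycine hydrochloride (cat.), Cs2CO3, 1,4-dioxane, 100 °C, Ar
Reagents that add atoms: none
Why: Ullmann-type diaryl ether synthesis, in which amino acid-ligated monovalent copper activates a C–I bond flanked only by fluorine and methoxy and couples it with the unhindered electron-rich phenol, should proceed cleanly because the acetal-masked ring offers the phenoxide no activated fluoride.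

Step 6
Reactants: 8 2-{4-fluoro-2,6-dimethoxy-3-[3,5-dimethoxy-4-(prop-2-en-1-yloxy)phenoxy]phenyl}-5,5-dimethyl-1,3-dioxane
Product: 9 4-[3-(5,5-dimethyl-1,3-dioxan-2-yl)-6-fluoro-2,4-dimethoxyphenoxy]-2,6-dimethoxyphenol
Conditions: Pd(PPh3)4 (cat.), morpholine, THF, rt, Ar
Reagents that add atoms: none
Why: Tsuji–Trost deallylation, in which zerovalent palladium ionises the allyl aryl ether to a pi-allyl complex that morpholine captures, should free the hindered phenol under basic conditions that leave the acetal and the aryl fluoride untouched.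

Step 7
Reactants: 3 2-(4-fluoro-3-iodo-2,6-dimethoxyphenyl)-5,5-dimethyl-1,3-dioxane; 10 3,5-dimethoxyphenol
Product: 12 3-(3,5-dimethoxyphenoxy)-4-fluoro-2,6-dimethoxybenzaldehyde, via dimer acetal 11 (not isolated)
Conditions: CuI (cat.), N,N-dimethylglycine hydrochloride (cat.), Cs2CO3, 1,4-dioxane, 100 °C, Ar; then 1 M aq. HCl, THF, rt
Reagents that add atoms: water, O
Why: The same Ullmann-type coupling should attach ring A to C1 of the masked ring B, and the dilute acid work-up then hydrolyses the electron-rich aryl acetal to restore the formyl group that activates the C2 fluoride.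

Step 8
Reactants: 12 3-(3,5-dimethoxyphenoxy)-4-fluoro-2,6-dimethoxybenzaldehyde; 9 4-[3-(5,5-dimethyl-1,3-dioxan-2-yl)-6-fluoro-2,4-dimethoxyphenoxy]-2,6-dimethoxyphenol
Product: 14 3-(3,5-dimethoxyphenoxy)-4-[4-(6-fluoro-3-formyl-2,4-dimethoxyphenoxy)-2,6-dimethoxyphenoxy]-2,6-dimethoxybenzaldehyde (rings A to D), via tetramer acetal 13 (not isolated)
Conditions: Cs2CO3, DMSO, 90 °C, Ar; then 1 M aq. HCl, THF, rt
Reagents that add atoms: water, O
Why: Nucleophilic aromatic substitution (addition–elimination) of the fluoride para to the formyl group by the 2,6-dimethoxyphenoxide of 9, whose own fluoride is inert because its ring carries an acetal, should form the B–O–C ether, and acetal hydrolysis then arms ring D for the next cycle.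

Step 9
Reactants: 14 ring A to D dialdehyde fluoride; 9 4-[3-(5,5-dimethyl-1,3-dioxan-2-yl)-6-fluoro-2,4-dimethoxyphenoxy]-2,6-dimethoxyphenol
Product: 16 hexamer trialdehyde fluoride (rings A to F; formyl at C5 of rings B, D and F; fluorine at C2 of ring F), via hexamer acetal 15 (not isolated)
Conditions: Cs2CO3, DMSO, 90 °C, Ar; then 1 M aq. HCl, THF, rt
Reagents that add atoms: water, O
Why: The nucleophilic aromatic substitution is repeated at the ring D fluoride, which is a far better leaving group than the aryloxide para to the ring B formyl group, and the acid work-up again unmasks the new formyl group.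

Step 10
Reactants: 1 4-fluoro-2,6-dimethoxybenzaldehyde; 17 2,4,6-trimethoxyphenol
Product: 18 2,6-dimethoxy-4-(2,4,6-trimethoxyphenoxy)benzaldehyde
Conditions: Cs2CO3, DMSO, 90 °C, Ar
Reagents that add atoms: none
Why: Nucleophilic aromatic substitution of the formyl-activated fluoride, which is flanked only by hydrogens, by the hindered 2,4,6-trimethoxyphenoxide should give the G–O–H ether.

Step 11
Reactants: 18 2,6-dimethoxy-4-(2,4,6-trimethoxyphenoxy)benzaldehyde
Product: 20 2,6-dimethoxy-4-(2,4,6-trimethoxyphenoxy)phenol, via aryl formate 19 (not isolated)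
Conditions: mCPBA, CH2Cl2, 0 °C; aq. Na2S2O3 wash; then HCl (cat.), MeOH added to the organic phase, rt, Ar
Reagents that add atoms: mCPBA (3-chloroperoxybenzoic acid), OOC(=O)c1cccc(Cl)c1
Why: Baeyer–Villiger oxidation of a 4-aryloxy-2,6-dimethoxybenzaldehyde, in which the electron-rich aryl group migrates in preference to hydride, followed by acid-catalysed methanolysis of the labile formate, should give the hindered phenol of ring G and rehearses the key step on one formyl group.

Step 12
Reactants: 16 hexamer trialdehyde fluoride; 20 2,6-dimethoxy-4-(2,4,6-trimethoxyphenoxy)phenol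
Product: 21 octamer trialdehyde (rings A to H; seventeen methoxy groups; formyl at C5 of rings B, D and F)
Conditions: Cs2CO3, DMSO, 90 °C, Ar
Reagents that add atoms: none
Why: A third nucleophilic aromatic substitution of the same type completes the chain, the hindered phenoxide of 20 displacing the ring F fluoride para to its formyl group.

Step 13
Reactants: 21 octamer trialdehyde
Product: 22 octamer tris(formate) (formyloxy at C5 of rings B, D and F)
Conditions: mCPBA (slight excess per formyl group), CH2Cl2, 0 °C; aq. Na2S2O3/NaHCO3 work-up, crude product taken on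
Reagents that add atoms: mCPBA (3-chloroperoxybenzoic acid), OOC(=O)c1cccc(Cl)c1
Why: Each formyl carbon should take up the peracid as a tetrahedral peroxy hemiacetal (Criegee intermediate), and migration of the aryl carbon to the proximal oxygen with loss of 3-chlorobenzoate then gives an aryl formate, so that three ring C5–O bonds form in one operation. The closest known reaction is the Baeyer–Villiger oxidation of 2,6-dialkoxybenzaldehydes to aryl formates, applied here at three sites of one substrate. No ring is closed and no stereocentre is created. The step needs aryl rather than hydride migration, which the two ortho methoxy groups and the para aryloxy oxygen of rings B, D and F secure by raising the migratory aptitude of C5. It also needs the peracid to spare the electron-rich rings A, C, E, G and H, which should hold because addition to a formyl group flanked by two donors is much faster at 0 °C than electrophilic hydroxylation of an arene, and because rings B, D and F stay deactivated first by formyl and then by formyloxy. The three sites share one local environment, so a single set of conditions should serve all of them.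

Step 14
Reactants: 22 octamer tris(formate)
Product: 23 octamer triphenol (hydroxyl at C5 of rings B, D and F; seventeen methoxy groups)
Conditions: HCl (cat.), MeOH/CH2Cl2, rt, Ar
Reagents that add atoms: none
Why: Acid-catalysed transesterification of aryl formates, which are among the most labile esters, should free the three phenols without passing through oxidation-prone phenoxides and before a boron halide could turn the formates into formylating agents (Fries-type formyl transfer).

Step 15
Reactants: 23 octamer triphenol
Product: 24 CNP0319661.0 (fully deprotected octamer, twenty hydroxyl groups)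
Conditions: BBr3 (excess), CH2Cl2, −78 °C to rt, Ar; MeOH quench
Reagents that add atoms: none
Why: Lewis acid-mediated cleavage of aryl methyl ethers, in which bromide attacks the O-methyl carbon of each boron-complexed ether, should remove all seventeen methyl groups while the diaryl ether bonds, which offer no sp3 carbon for bromide attack, stay intact.

Compound list
1 | 4-fluoro-2,6-dimethoxybenzaldehyde | COc1cc(F)cc(OC)c1C=O | starting material
2 | 4-fluoro-3-iodo-2,6-dimethoxybenzaldehyde | COc1cc(F)c(I)c(OC)c1C=O | intermediate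
3 | 2-(4-fluoro-3-iodo-2,6-dimethoxyphenyl)-5,5-dimethyl-1,3-dioxane | COc1cc(F)c(I)c(OC)c1C2OCC(C)(C)CO2 | intermediate
4 | 4-hydroxy-3,5-dimethoxybenzaldehyde | COc1cc(C=O)cc(OC)c1O | starting material
5 | 3,5-dimethoxy-4-(prop-2-en-1-yloxy)benzaldehyde | C=CCOc1c(OC)cc(C=O)cc1OC | intermediate
6 | 3,5-dimethoxy-4-(prop-2-en-1-yloxy)phenyl formate | C=CCOc1c(OC)cc(OC=O)cc1OC | intermediate
7 | 3,5-dimethoxy-4-(prop-2-en-1-yloxy)phenol | C=CCOc1c(OC)cc(O)cc1OC | intermediate
8 | 2-{4-fluoro-2,6-dimethoxy-3-[3,5-dimethoxy-4-(prop-2-en-1-yloxy)phenoxy]phenyl}-5,5-dimethyl-1,3-dioxane | C=CCOc1c(OC)cc(Oc2c(F)cc(OC)c(C3OCC(C)(C)CO3)c2OC)cc1OC | intermediate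
9 | 4-[3-(5,5-dimethyl-1,3-dioxan-2-yl)-6-fluoro-2,4-dimethoxyphenoxy]-2,6-dimethoxyphenol | Oc1c(OC)cc(Oc2c(F)cc(OC)c(C3OCC(C)(C)CO3)c2OC)cc1OC | intermediate
10 | 3,5-dimethoxyphenol | COc1cc(O)cc(OC)c1 | starting material
11 | 2-[3-(3,5-dimethoxyphenoxy)-4-fluoro-2,6-dimethoxyphenyl]-5,5-dimethyl-1,3-dioxane | COc1cc(OC)cc(Oc2c(F)cc(OC)c(C3OCC(C)(C)CO3)c2OC)c1 | intermediate
12 | 3-(3,5-dimethoxyphenoxy)-4-fluoro-2,6-dimethoxybenzaldehyde | COc1cc(OC)cc(Oc2c(F)cc(OC)c(C=O)c2OC)c1 | intermediate
13 | 3-(3,5-dimethoxyphenoxy)-4-{4-[3-(5,5-dimethyl-1,3-dioxan-2-yl)-6-fluoro-2,4-dimethoxyphenoxy]-2,6-dimethoxyphenoxy}-2,6-dimethoxybenzaldehyde (tetramer acetal) | COc1cc(OC)cc(Oc2c(Oc3c(OC)cc(Oc4c(F)cc(OC)c(C5OCC(C)(C)CO5)c4OC)cc3OC)cc(OC)c(C=O)c2OC)c1 | intermediate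
14 | 3-(3,5-dimethoxyphenoxy)-4-[4-(6-fluoro-3-formyl-2,4-dimethoxyphenoxy)-2,6-dimethoxyphenoxy]-2,6-dimethoxybenzaldehyde (tetramer dialdehyde fluoride) | COc1cc(OC)cc(Oc2c(Oc3c(OC)cc(Oc4c(F)cc(OC)c(C=O)c4OC)cc3OC)cc(OC)c(C=O)c2OC)c1 | intermediate
15 | hexamer acetal (rings A to F; formyl at C5 of rings B and D; ring F with fluorine at C2 and 5,5-dimethyl-1,3-dioxan-2-yl at C5) | COc1cc(OC)cc(Oc2c(Oc3c(OC)cc(Oc4c(Oc5c(OC)cc(Oc6c(F)cc(OC)c(C7OCC(C)(C)CO7)c6OC)cc5OC)cc(OC)c(C=O)c4OC)cc3OC)cc(OC)c(C=O)c2OC)c1 | intermediate
16 | hexamer trialdehyde fluoride (rings A to F; formyl at C5 of rings B, D and F; fluorine at C2 of ring F) | COc1cc(OC)cc(Oc2c(Oc3c(OC)cc(Oc4c(Oc5c(OC)cc(Oc6c(F)cc(OC)c(C=O)c6OC)cc5OC)cc(OC)c(C=O)c4OC)cc3OC)cc(OC)c(C=O)c2OC)c1 | intermediate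
17 | 2,4,6-trimethoxyphenol | COc1cc(OC)c(O)c(OC)c1 | starting material
18 | 2,6-dimethoxy-4-(2,4,6-trimethoxyphenoxy)benzaldehyde | COc1cc(OC)c(Oc2cc(OC)c(C=O)c(OC)c2)c(OC)c1 | intermediate
19 | 2,6-dimethoxy-4-(2,4,6-trimethoxyphenoxy)phenyl formate | COc1cc(OC)c(Oc2cc(OC)c(OC=O)c(OC)c2)c(OC)c1 | intermediate
20 | 2,6-dimethoxy-4-(2,4,6-trimethoxyphenoxy)phenol | COc1cc(OC)c(Oc2cc(OC)c(O)c(OC)c2)c(OC)c1 | intermediate
21 | octamer trialdehyde (seventeen methoxy groups; formyl at C5 of rings B, D and F) | COc1cc(OC)cc(Oc2c(Oc3c(OC)cc(Oc4c(Oc5c(OC)cc(Oc6c(Oc7c(OC)cc(Oc8c(OC)cc(OC)cc8OC)cc7OC)cc(OC)c(C=O)c6OC)cc5OC)cc(OC)c(C=O)c4OC)cc3OC)cc(OC)c(C=O)c2OC)c1 | intermediate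
22 | octamer tris(formate) (formyloxy at C5 of rings B, D and F) | COc1cc(OC)cc(Oc2c(Oc3c(OC)cc(Oc4c(Oc5c(OC)cc(Oc6c(Oc7c(OC)cc(Oc8c(OC)cc(OC)cc8OC)cc7OC)cc(OC)c(OC=O)c6OC)cc5OC)cc(OC)c(OC=O)c4OC)cc3OC)cc(OC)c(OC=O)c2OC)c1 | intermediate
23 | octamer triphenol (hydroxyl at C5 of rings B, D and F; seventeen methoxy groups) | COc1cc(OC)cc(Oc2c(Oc3c(OC)cc(Oc4c(Oc5c(OC)cc(Oc6c(Oc7c(OC)cc(Oc8c(OC)cc(OC)cc8OC)cc7OC)cc(OC)c(O)c6OC)cc5OC)cc(OC)c(O)c4OC)cc3OC)cc(OC)c(O)c2OC)c1 | intermediate
24 | CNP0319661.0 (octamer with twenty free hydroxyl groups) | Oc1cc(O)cc(Oc2c(Oc3c(O)cc(Oc4c(Oc5c(O)cc(Oc6c(Oc7c(O)cc(Oc8c(O)cc(O)cc8O)cc7O)cc(O)c(O)c6O)cc5O)cc(O)c(O)c4O)cc3O)cc(O)c(O)c2O)c1 | target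

Total step count: 15. Longest linear sequence: 10 steps (steps 3, 4, 5, 6, 8, 9, 12, 13, 14, 15).

Steps most likely to fail

Step 13. The peracid may hydroxylate the unsubstituted carbons of the trioxygenated rings A and H while the third formyl group is still reacting. Hydride instead of aryl migration at one site would leave a carboxylic acid, and partial loss of formate on work-up would give mixtures. The fallback sets out from 21 and replaces the electrophilic peracid by a nucleophilic peroxide. Treatment with 30% H2O2 and catalytic H2SO4 in MeOH/CH2Cl2 at room temperature (the acid-catalysed Dakin oxidation already used in step 4) should add hydrogen peroxide only to the protonated formyl groups. The formates of 22 are methanolysed as they form, so the route is rejoined at triphenol 23 and step 14 is absorbed; no compound outside the list arises (F0).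

Step 15. Cleavage may stall at some of the seventeen methyl ethers once partly demethylated boron aryloxides precipitate, and the free polyphenol may oxidise in air during aqueous work-up and chromatography. The fallback sets out from 23. After the same BBr3 treatment and methanol quench, the crude material is not purified but acetylated (Ac2O, pyridine, DMAP, Ar) to the eicosaacetate F1. This derivative should be air-stable and soluble in organic solvents, and can be separated on silica from congeners that still carry methoxy groups, which can be resubmitted to BBr3. Oxygen-free acidic methanolysis (HCl in MeOH, Ar) should then release 24.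

Step 8. Addition of the doubly ortho-substituted phenoxide to a fluoride whose neighbour is already an aryloxy group, a pi-donor to the reacting carbon, may be slow. Oxidation of the phenoxide or O-demethylation next to the formyl group could then overtake the substitution. The fallback inverts the order of the two ether-forming events on ring B. It sets out from iodo aldehyde 2, in which an inductively withdrawing iodine flanks the fluoride, and phenol 9. The same Cs2CO3/DMSO displacement should give the iodo trimer acetal F2. Ullmann-type coupling of its C–I bond with an excess of the small phenol 10 (CuI, N,N-dimethylglycine hydrochloride, Cs2CO3, 1,4-dioxane, 100 °C) should then give tetramer acetal 13, where the route is rejoined before the acid work-up of step 8.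

Further compounds
F0 | step 13 | none | none
F1 | step 15 | eicosaacetate of 24 (all twenty hydroxyl groups acetylated) | CC(=O)Oc1cc(OC(C)=O)cc(Oc2c(Oc3c(OC(C)=O)cc(Oc4c(Oc5c(OC(C)=O)cc(Oc6c(Oc7c(OC(C)=O)cc(Oc8c(OC(C)=O)cc(OC(C)=O)cc8OC(C)=O)cc7OC(C)=O)cc(OC(C)=O)c(OC(C)=O)c6OC(C)=O)cc5OC(C)=O)cc(OC(C)=O)c(OC(C)=O)c4OC(C)=O)cc3OC(C)=O)cc(OC(C)=O)c(OC(C)=O)c2OC(C)=O)c1
F2 | step 8 | 4-{4-[3-(5,5-dimethyl-1,3-dioxan-2-yl)-6-fluoro-2,4-dimethoxyphenoxy]-2,6-dimethoxyphenoxy}-3-iodo-2,6-dimethoxybenzaldehyde | COc1cc(Oc2c(OC)cc(Oc3c(F)cc(OC)c(C4OCC(C)(C)CO4)c3OC)cc2OC)c(I)c(OC)c1C=O
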